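**Strategy.** Lactucaxanthin is C2-symmetric, so one C15 ring unit is made and joined twice to the C10 trienedial by Wittig olefination. In each ring (C1–C6) the allylic carbinol C3 sits next to the trisubstituted C4=C5 alkene whose C5 bears a methyl group: the retron of a trans-selective alkylative alkyne–aldehyde cyclisation. An acyclic 5-alkynal carrying the gem-dimethyl carbon C1 and the C6 stereocentre (from a chirality-transferring anionic oxy-Cope rearrangement) is closed by zerovalent palladium with methylboronic acid. One operation forms the C3–C4 bond, the ring, the C4=C5 alkene, the C5 methyl group and the C3 carbinol, which a Mitsunobu esterification then inverts.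

Key step: step 4

Remark: the SMILES is read as all-E (3R,6R,3'R,6'R)-ε,ε-carotene-3,3'-diol (OH and polyene chain trans on each ring). Carotenoid numbering is used for ring atoms. Allenylboronic acid pinacol ester, (bromoethynyl)trimethylsilane and the C10 trienedial are taken as commercial.

Step 1
Reactants: 1 3-methylbut-2-enal; 2 allenylboronic acid pinacol ester
Product: 4 (4R)-6-methylhept-5-en-1-yn-4-ol, via pinacol borate ester 3 (not isolated)
Conditions: (R)-TRIP [(R)-3,3'-bis(2,4,6-triisopropylphenyl)-1,1'-binaphthyl-2,2'-diyl hydrogen phosphate] (5 mol %), 4 Å molecular sieves, toluene, 0 °C; aq. NaHCO3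
Reagents that add atoms: allenylboronic acid pinacol ester 2, C=C=CB1OC(C)(C)C(C)(C)O1
Why: Chiral phosphoric acid-catalysed propargylboration, in which the acid activates the boronate and the allenyl group is delivered through a six-membered chair (SE2') to the Re face of the enal, the catalyst enantiomer being chosen for that face, which sets the 4R carbinol.

Step 2
Reactants: 4 (4R)-6-methylhept-5-en-1-yn-4-ol; 5 (bromoethynyl)trimethylsilane
Product: 7 (3E,6R)-8-methyl-1-(trimethylsilyl)nona-3,7-dien-1-yn-6-ol, via alkenylzirconocene chloride 6 (not isolated)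
Conditions: Cp2Zr(H)Cl (2.2 equiv), THF, 0 °C to rt, dark; then 5 (1.1 equiv), Pd(PPh3)4 (5 mol %), ZnCl2 (30 mol %), rt; aq. NH4Cl
Reagents that add atoms: (bromoethynyl)trimethylsilane 5, C[Si](C)(C)C#CBr
Why: Syn-hydrozirconation of the terminal alkyne (the first equivalent only zirconates the hydroxyl group, and the trisubstituted alkene is inert) fixes the E geometry, and the alkenylzirconocene couples with retention with the bromoalkyne in a Negishi coupling with ZnCl2 as transmetalation shuttle.

Step 3
Reactants: 7 (3E,6R)-8-methyl-1-(trimethylsilyl)nona-3,7-dien-1-yn-6-ol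
Product: 10 (4R)-4-ethynyl-3,3-dimethylhex-5-enal, via potassium enolate 8 (not isolated), via silylated alkynal 9 (not isolated)
Conditions: KH (1.2 equiv), 18-crown-6 (1.2 equiv), THF, 0 to 40 °C; inverse quench into AcOH/THF, −78 °C; crude in MeOH, K2CO3 (0.2 equiv), 0 °C
Reagents that add atoms: none
Why: Anionic oxy-Cope rearrangement through a chair in which the alkoxide is equatorial (an axial alkoxide would clash with the axial methyl of the prenyl terminus) and the E-enyne substituent is equatorial, so the carbinol configuration is relayed to C6 (R) while C1 becomes quaternary; protonation gives the aldehyde and K2CO3/MeOH removes the alkynyl silyl group.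

Step 4
Reactants: 10 (4R)-4-ethynyl-3,3-dimethylhex-5-enal; 11 methylboronic acid
Product: 12 (1S,4R)-4-ethenyl-3,5,5-trimethylcyclohex-2-en-1-ol
Conditions: Pd2(dba)3 (2.5 mol %), PCy3 (10 mol %), MeB(OH)2 (2.5 equiv), degassed MeOH, 60 °C
Reagents that add atoms: methylboronic acid 11, CB(O)O
Why: Zerovalent palladium bound to the terminal alkyne attacks the boron-activated aldehyde through C4 on the face opposite to the metal (anti-Wacker-type oxidative addition), giving an alkenyl divalent palladium alkoxide with palladium on C5 trans to the new C3–C4 bond; methyl transfer from the alkoxide-bound boron and reductive elimination then place the methyl group on C5. The closest known reaction type is the palladium-catalysed trans-selective alkylative cyclisation of 5-alkynals with organoboron reagents to cyclohex-2-en-1-ols. The six-membered ring closes 6-exo-trig at the carbonyl group with both alkyne carbons ending inside the ring (endo mode for the alkyne), so the ring fixes the C4=C5 geometry. The new stereocentre C3 is controlled by the existing C6 centre through a half-chair in which the C3 oxygen is pseudoequatorial (avoiding the syn-axial methyl on C1) and the C6 vinyl group is pseudoaxial (avoiding the palladium-bearing C5), which should give the 3,6-cis (3S) alcohol that step 5 inverts. The step needs endo over 5-exo closure, which attack through the unsubstituted alkyne terminus, the gem-dimethyl effect and the PCy3 ligand should secure, and chemoselectivity over the vinyl group, which zerovalent palladium leaves untouched. The terminal alkyne and the methyl donor are the untested variables of this known reaction type.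

Step 5
Reactants: 12 (1S,4R)-4-ethenyl-3,5,5-trimethylcyclohex-2-en-1-ol; 13 benzoic acid
Product: 14 (1R,4R)-4-ethenyl-3,5,5-trimethylcyclohex-2-en-1-yl benzoate
Conditions: PPh3, diisopropyl azodicarboxylate, BzOH, THF, 0 °C to rt
Reagents that add atoms: benzoic acid 13, OC(=O)c1ccccc1
Why: Mitsunobu reaction, in which benzoate displaces the alkoxyphosphonium by SN2 and inverts C3 to R (3,6-trans), the ester then shielding the acid-labile allylic oxygen, while any 3,6-trans alcohol from step 4 converges on 14 with BzCl/pyridine.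

Step 6
Reactants: 14 (1R,4R)-4-ethenyl-3,5,5-trimethylcyclohex-2-en-1-yl benzoate; 15 but-3-en-2-one
Product: 16 (1R,4R)-3,5,5-trimethyl-4-[(1E)-3-oxobut-1-en-1-yl]cyclohex-2-en-1-yl benzoate
Conditions: second-generation Hoveyda–Grubbs catalyst RuCl2(H2IMes)(=CH-C6H4-2-OiPr) (5 mol %), but-3-en-2-one (5 equiv), CH2Cl2, 40 °C
Reagents that add atoms: but-3-en-2-one 15, CC(=O)C=C
Why: Olefin cross-metathesis between the monosubstituted vinyl group and the electron-poor enone partner should be E-selective and leave the trisubstituted ring alkene untouched.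

Step 7
Reactants: 16 (1R,4R)-3,5,5-trimethyl-4-[(1E)-3-oxobut-1-en-1-yl]cyclohex-2-en-1-yl benzoate; 17 vinylmagnesium bromide
Product: 18 (1R,4R)-4-[(1E)-3-hydroxy-3-methylpenta-1,4-dien-1-yl]-3,5,5-trimethylcyclohex-2-en-1-yl benzoate (C9 epimers)
Conditions: CH2=CHMgBr (1.3 equiv), THF, −78 °C; aq. NH4Cl
Reagents that add atoms: vinylmagnesium bromide 17, C=C[Mg]Br
Why: Grignard 1,2-addition to the enone carbonyl at −78 °C should outpace attack on the benzoate, and the new carbinol centre C9 is formed as a mixture that step 8 erases.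

Step 8
Reactants: 18 (1R,4R)-4-[(1E)-3-hydroxy-3-methylpenta-1,4-dien-1-yl]-3,5,5-trimethylcyclohex-2-en-1-yl benzoate; 19 triphenylphosphine hydrobromide
Product: 20 {(2E,4E)-5-[(1R,4R)-4-(benzoyloxy)-2,6,6-trimethylcyclohex-2-en-1-yl]-3-methylpenta-2,4-dien-1-yl}triphenylphosphonium bromide
Conditions: PPh3·HBr (1.05 equiv), CH2Cl2, 0 °C to rt; precipitation from EtOAc
Reagents that add atoms: triphenylphosphine hydrobromide 19, [Br-].[PH+](c1ccccc1)(c1ccccc1)c1ccccc1
Why: Acid-promoted ionisation of the tertiary bis-allylic alcohol gives a pentadienyl cation that PPh3 captures at the primary terminus (allylic transposition, the standard preparation of C15 Wittig salts), the 9E geometry being thermodynamically favoured and the allylic benzoate surviving.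

Step 9
Reactants: 20 the C15 phosphonium bromide (2.1 equiv); 21 (2E,4E,6E)-2,7-dimethylocta-2,4,6-trienedial
Product: 24 lactucaxanthin, (3R,6R,3'R,6'R)-ε,ε-carotene-3,3'-diol, via apo-carotenal benzoate 22 (not isolated), via lactucaxanthin dibenzoate 23 (not isolated)
Conditions: NaOMe (6 equiv), MeOH/CH2Cl2, 0 °C to rt, argon, dim light; then reflux in heptane; crystallisation
Reagents that add atoms: (2E,4E,6E)-2,7-dimethylocta-2,4,6-trienedial 21, O=C/C(C)=C/C=C/C=C(C)/C=O
Why: Twofold Wittig olefination of the C10 dialdehyde builds C11=C12 and C11'=C12', excess NaOMe then cleaves both benzoates by transesterification, and heating should equilibrate 11Z isomers to the all-E polyene without touching C3 or C6.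

**Compound list**

1 | 3-methylbut-2-enal | CC(C)=CC=O | starting material
2 | allenylboronic acid pinacol ester | C=C=CB1OC(C)(C)C(C)(C)O1 | starting material
3 | pinacol borate ester of 4 | CC(C)=C[C@@H](CC#C)OB1OC(C)(C)C(C)(C)O1 | intermediate
4 | (4R)-6-methylhept-5-en-1-yn-4-ol | CC(C)=C[C@H](O)CC#C | intermediate
5 | (bromoethynyl)trimethylsilane | C[Si](C)(C)C#CBr | starting material
6 | (E)-alkenylzirconocene chloride from 4 (oxygen also zirconated) | CC(C)=C[C@@H](C/C=C/[Zr](Cl)(C1C=CC=C1)C1C=CC=C1)O[Zr](Cl)(C1C=CC=C1)C1C=CC=C1 | intermediate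
7 | (3E,6R)-8-methyl-1-(trimethylsilyl)nona-3,7-dien-1-yn-6-ol | CC(C)=C[C@H](O)C/C=C/C#C[Si](C)(C)C | intermediate
8 | potassium enolate of 9 | [K+].[O-]C=CC(C)(C)[C@H](C#C[Si](C)(C)C)C=C | intermediate
9 | (4R)-4-ethenyl-3,3-dimethyl-6-(trimethylsilyl)hex-5-ynal | O=CCC(C)(C)[C@H](C#C[Si](C)(C)C)C=C | intermediate
10 | (4R)-4-ethynyl-3,3-dimethylhex-5-enal | O=CCC(C)(C)[C@H](C#C)C=C | intermediate
11 | methylboronic acid | CB(O)O | starting material
12 | (1S,4R)-4-ethenyl-3,5,5-trimethylcyclohex-2-en-1-ol | CC1=C[C@@H](O)CC(C)(C)[C@H]1C=C | intermediate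
13 | benzoic acid | OC(=O)c1ccccc1 | starting material
14 | (1R,4R)-4-ethenyl-3,5,5-trimethylcyclohex-2-en-1-yl benzoate | CC1=C[C@H](OC(=O)c2ccccc2)CC(C)(C)[C@H]1C=C | intermediate
15 | but-3-en-2-one | CC(=O)C=C | starting material
16 | (1R,4R)-3,5,5-trimethyl-4-[(1E)-3-oxobut-1-en-1-yl]cyclohex-2-en-1-yl benzoate | CC1=C[C@H](OC(=O)c2ccccc2)CC(C)(C)[C@H]1/C=C/C(C)=O | intermediate
17 | vinylmagnesium bromide | C=C[Mg]Br | starting material
18 | (1R,4R)-4-[(1E)-3-hydroxy-3-methylpenta-1,4-dien-1-yl]-3,5,5-trimethylcyclohex-2-en-1-yl benzoate (C9 epimers) | CC1=C[C@H](OC(=O)c2ccccc2)CC(C)(C)[C@H]1/C=C/C(C)(O)C=C | intermediate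
19 | triphenylphosphine hydrobromide | [Br-].[PH+](c1ccccc1)(c1ccccc1)c1ccccc1 | starting material
20 | {(2E,4E)-5-[(1R,4R)-4-(benzoyloxy)-2,6,6-trimethylcyclohex-2-en-1-yl]-3-methylpenta-2,4-dien-1-yl}triphenylphosphonium bromide | CC1=C[C@H](OC(=O)c2ccccc2)CC(C)(C)[C@H]1/C=C/C(C)=C/C[P+](c1ccccc1)(c1ccccc1)c1ccccc1.[Br-] | intermediate
21 | (2E,4E,6E)-2,7-dimethylocta-2,4,6-trienedial | O=C/C(C)=C/C=C/C=C(C)/C=O | starting material
22 | (3R,6R)-3-benzoyloxy-12'-apo-ε-caroten-12'-al | CC1=C[C@H](OC(=O)c2ccccc2)CC(C)(C)[C@H]1/C=C/C(C)=C/C=C/C(C)=C/C=C/C=C(C)/C=O | intermediate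
23 | lactucaxanthin 3,3'-dibenzoate | CC1=C[C@H](OC(=O)c2ccccc2)CC(C)(C)[C@H]1/C=C/C(C)=C/C=C/C(C)=C/C=C/C=C(C)/C=C/C=C(C)/C=C/[C@H]1C(C)=C[C@H](OC(=O)c2ccccc2)CC1(C)C | intermediate
24 | lactucaxanthin, (3R,6R,3'R,6'R)-ε,ε-carotene-3,3'-diol | CC1=C[C@H](O)CC(C)(C)[C@H]1/C=C/C(C)=C/C=C/C(C)=C/C=C/C=C(C)/C=C/C=C(C)/C=C/[C@H]1C(C)=C[C@H](O)CC1(C)C | target

**Step count.** Total steps: 9. Longest linear sequence: 9 steps (1 to 24).

**Steps most likely to fail**

Step 4. The closure may go 5-exo through the internal alkyne carbon, the terminal alkyne may oligomerise at zerovalent palladium, or slow methyl transfer from boron may lead to protodepalladation. The fallback is an intramolecular Nozaki–Hiyama–Kishi closure of the same C3–C4 bond. It sets out from 9 (isolated by leaving out the K2CO3/MeOH treatment of step 3) and comes back at 12.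
- 9 is converted with HC(OMe)3 and pyridinium p-toluenesulfonate in MeOH into the dimethyl acetal (3R)-3-ethenyl-6,6-dimethoxy-4,4-dimethyl-1-(trimethylsilyl)hex-1-yne F1.
- Ni(acac)2/AlMe3-catalysed syn-addition of MeMgBr across the silylalkyne (magnesium on the silicon-bearing carbon), then protonation, gives the alkenylsilane (1Z,3R)-3-ethenyl-6,6-dimethoxy-2,4,4-trimethyl-1-(trimethylsilyl)hex-1-ene F2.
- N-iodosuccinimide in MeCN replaces silicon by iodine with retention and gives (1Z,3R)-3-ethenyl-1-iodo-6,6-dimethoxy-2,4,4-trimethylhex-1-ene F3.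
- Pyridinium p-toluenesulfonate in wet acetone frees the aldehyde (4R,5Z)-4-ethenyl-6-iodo-3,3,5-trimethylhex-5-enal F4.
- CrCl2 with catalytic NiCl2 in DMSO adds the alkenylchromium to the aldehyde and gives 12.

Step 3. The alkoxide may fragment into the enal and a stabilised pentenynyl anion that recombines without stereospecificity (eroding the chirality transfer), or base may strip the silyl group early or isomerise the skipped enyne. The fallback is an iridium-catalysed allylic alkylation followed by one-carbon homologation. It sets out from 5 and comes back at 9.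
- Stille coupling of 5 with (E)-3-(tributylstannyl)prop-2-en-1-ol (Pd(PPh3)4, CuI) gives (2E)-5-(trimethylsilyl)pent-2-en-4-yn-1-ol F5.
- Methyl chloroformate/pyridine gives methyl (2E)-5-(trimethylsilyl)pent-2-en-4-yn-1-yl carbonate F6.
- [Ir(cod)Cl]2 with a Feringa-type phosphoramidite (enantiomer chosen for the 3R product) and the trimethylsilyl ketene acetal of methyl isobutyrate gives the branched ester methyl (3R)-3-ethenyl-2,2-dimethyl-5-(trimethylsilyl)pent-4-ynoate F7.
- i-Bu2AlH at −78 °C gives (3R)-3-ethenyl-2,2-dimethyl-5-(trimethylsilyl)pent-4-ynal F8.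
- Ph3P=CHOMe gives (5R)-5-ethenyl-1-methoxy-4,4-dimethyl-7-(trimethylsilyl)hept-1-en-6-yne F9 (E/Z mixture).
- Mild aqueous acid hydrolysis gives 9, which re-enters step 3 at the K2CO3/MeOH treatment.

Step 5. The allylic alkoxyphosphonium may ionise, leading to elimination to a cyclohexadiene or SN2' scrambling in place of clean inversion. The fallback sets C3 by reagent control. It sets out from 12 and comes back at 14.
- MnO2 in CH2Cl2 oxidises 12 to (4R)-4-ethenyl-3,5,5-trimethylcyclohex-2-en-1-one F10.
- Catecholborane with (S)-2-methyl-CBS-oxazaborolidine (alkenyl arm as the large group) should give (1R,4R)-4-ethenyl-3,5,5-trimethylcyclohex-2-en-1-ol F11.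
- BzCl, pyridine and 4-(dimethylamino)pyridine give 14.

**Further compounds**

F1 | step 4 | (3R)-3-ethenyl-6,6-dimethoxy-4,4-dimethyl-1-(trimethylsilyl)hex-1-yne | COC(OC)CC(C)(C)[C@H](C#C[Si](C)(C)C)C=C
F2 | step 4 | (1Z,3R)-3-ethenyl-6,6-dimethoxy-2,4,4-trimethyl-1-(trimethylsilyl)hex-1-ene | COC(OC)CC(C)(C)[C@H](/C(C)=C\[Si](C)(C)C)C=C
F3 | step 4 | (1Z,3R)-3-ethenyl-1-iodo-6,6-dimethoxy-2,4,4-trimethylhex-1-ene | COC(OC)CC(C)(C)[C@H](/C(C)=C\I)C=C
F4 | step 4 | (4R,5Z)-4-ethenyl-6-iodo-3,3,5-trimethylhex-5-enal | O=CCC(C)(C)[C@H](/C(C)=C\I)C=C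
F5 | step 3 | (2E)-5-(trimethylsilyl)pent-2-en-4-yn-1-ol | OC/C=C/C#C[Si](C)(C)C
F6 | step 3 | methyl (2E)-5-(trimethylsilyl)pent-2-en-4-yn-1-yl carbonate | COC(=O)OC/C=C/C#C[Si](C)(C)C
F7 | step 3 | methyl (3R)-3-ethenyl-2,2-dimethyl-5-(trimethylsilyl)pent-4-ynoate | COC(=O)C(C)(C)[C@H](C#C[Si](C)(C)C)C=C
F8 | step 3 | (3R)-3-ethenyl-2,2-dimethyl-5-(trimethylsilyl)pent-4-ynal | O=CC(C)(C)[C@H](C#C[Si](C)(C)C)C=C
F9 | step 3 | (5R)-5-ethenyl-1-methoxy-4,4-dimethyl-7-(trimethylsilyl)hept-1-en-6-yne | COC=CC(C)(C)[C@H](C#C[Si](C)(C)C)C=C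
F10 | step 5 | (4R)-4-ethenyl-3,5,5-trimethylcyclohex-2-en-1-one | CC1=CC(=O)CC(C)(C)[C@H]1C=C
F11 | step 5 | (1R,4R)-4-ethenyl-3,5,5-trimethylcyclohex-2-en-1-ol | CC1=C[C@H](O)CC(C)(C)[C@H]1C=C
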